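**Retrosynthetic overview**
- Target ⇐ late epoxidation of the (Z)-C3=C4 olefin; γ-lactone ⇐ C8-hydroxyl-directed anti reduction of a C6 ketone, then lactonisation.
- Ten-membered ring ⇐ four-atom ring expansion of a cyclohexenone α-ketol: the C10 alkenyl unit adds to the C1 ketone (transient six-membered ring), then the old C1–C6 bond is cut (two-electron Dowd–Beckwith-type).
- α-Ketol ⇐ Barbier union (C6–C7) of a racemic 2-hydroxycyclohexenone (from m-cresol by Birch reduction) with a 2-(bromomethyl)enoate.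
- Bromo-enoate ⇐ 2-bromoacrolein + allyl MOM ether (alkoxyallylboration sets C8 and C9) + angelic acid + methyl 2-(bromomethyl)acrylate (cross-metathesis).
- Ring order: cyclohexene ring A (carries the Z olefin) → transient bicyclo[4.4.0] → cyclodecene → γ-lactone → epoxide.

Assumption: atoms are named by germacrane numbering (C1 ring ketone, C3–C4 epoxide, C6 lactone O–CH, C7, C8 CHOH, C9 CH–O-angeloyl, C10 C(=CH2), C11–C13 methylene-lactone carbons, C14 the CH2 on C10), which makes the target (3S,4R,6R,7R,8S,9S).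

**Step 1**
Reactants: 1 3-methylphenol
Product: 2 1-methoxy-3-methylbenzene
Conditions: MeI, K2CO3, acetone, 56 °C
Reagents that add atoms: iodomethane (CI)
Why: Williamson O-methylation of the phenoxide (SN2) gives the aryl ether needed for a regioselective Birch reduction; no stereocentre.

**Step 2**
Reactants: 2 1-methoxy-3-methylbenzene
Product: 3 1-methoxy-5-methylcyclohexa-1,4-diene
Conditions: Li, NH3 (l), t-BuOH, THF, −78 to −33 °C
Reagents that add atoms: none
Why: Birch reduction leaves the methoxy- and methyl-bearing carbons on the two surviving double bonds, so the enol ether and the future C3=C4 olefin are placed 1,4 with fixed regiochemistry; no stereocentre.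

**Step 3**
Reactants: 3 1-methoxy-5-methylcyclohexa-1,4-diene
Product: 5 2-hydroxy-5-methylcyclohex-4-en-1-one (racemic), via hemiketal diol 4 (not isolated)
Conditions: K2OsO4·2H2O (1 mol %), NMO, acetone/H2O, 0 °C
Reagents that add atoms: N-methylmorpholine N-oxide (C[N+]1([O-])CCOCC1); water (O)
Why: Upjohn dihydroxylation takes the electron-rich enol-ether double bond rather than the trisubstituted olefin and the hemiketal loses methanol, giving the ketone at the future C6 and a racemic carbinol at the future C1 that is erased in step 8.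

**Step 4**
Reactants: 6 3-(methoxymethoxy)prop-1-ene; 7 2-bromoprop-2-enal
Product: 9 (3R,4S)-2-bromo-4-(methoxymethoxy)hexa-1,5-dien-3-ol, via alkoxyallylborane 8 (not isolated)
Conditions: 6, s-BuLi, THF, −78 °C; (+)-Ipc2BOMe; BF3·OEt2; then 7, −78 °C; NaOH, H2O2
Reagents that add atoms: none
Why: Brown alkoxyallylboration: the (Z)-γ-alkoxyallylborane reacts through a chair transition state to give the syn (threo) diol monoether, and the isopinocampheyl groups from (−)-α-pinene direct addition to the Re face of the aldehyde, setting C9 and C8 as (3R,4S) in this compound.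

**Step 5**
Reactants: 9 (3R,4S)-2-bromo-4-(methoxymethoxy)hexa-1,5-dien-3-ol; 10 (2Z)-2-methylbut-2-enoic acid
Product: 12 (3R,4S)-2-bromo-4-(methoxymethoxy)hexa-1,5-dien-3-yl (2Z)-2-methylbut-2-enoate, via mixed anhydride 11 (not isolated)
Conditions: 10, 2,4,6-trichlorobenzoyl chloride, Et3N, toluene, 25 °C; then 9, DMAP, 25 °C
Reagents that add atoms: none
Why: Yamaguchi esterification acylates the free C9 hydroxyl with retention and is mild enough to keep the (Z)-angelate geometry; C8 stays masked as the MOM ether.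

**Step 6**
Reactants: 12 (3R,4S)-2-bromo-4-(methoxymethoxy)hexa-1,5-dien-3-yl (2Z)-2-methylbut-2-enoate; 13 methyl 2-(bromomethyl)prop-2-enoate
Product: 14 methyl (2Z,4S,5R)-6-bromo-2-(bromomethyl)-4-(methoxymethoxy)-5-{[(2Z)-2-methylbut-2-enoyl]oxy}hepta-2,6-dienoate
Conditions: 13 (5 equiv), second-generation Hoveyda–Grubbs catalyst (5 mol %), CH2Cl2, 40 °C
Reagents that add atoms: none
Why: Olefin cross-metathesis engages only the monosubstituted vinyl group (vinyl bromide and angelate are inert) and gives the trisubstituted enoate with the chain trans to the ester, as with methacrylates; no stereocentre is touched.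

**Step 7**
Reactants: 5 2-hydroxy-5-methylcyclohex-4-en-1-one; 14 methyl (2Z,4S,5R)-6-bromo-2-(bromomethyl)-4-(methoxymethoxy)-5-{[(2Z)-2-methylbut-2-enoyl]oxy}hepta-2,6-dienoate
Product: 16 methyl (3R,4S,5R)-6-bromo-3-(1,2-dihydroxy-5-methylcyclohex-4-en-1-yl)-4-(methoxymethoxy)-2-methylidene-5-{[(2Z)-2-methylbut-2-enoyl]oxy}hept-6-enoate (ring hydroxyls cis; both ring configurations), via allylindium species 15 (not isolated)
Conditions: indium powder, THF/H2O (4:1), 25 °C, neutral work-up
Reagents that add atoms: none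
Why: Barbier-type indium allylation adds the γ-carbon (C7) of the allylindium to the hydroxyl-activated ketone (SE2′), forming C6–C7; C7 is set by allylic 1,3-strain control (C8–H eclipsing the olefin, attack anti to the bulky C9 branch, with chelation by the MOM group suppressed in water), and the two ring carbinol centres are a mixture that converges later.

**Step 8**
Reactants: 16 the Barbier diol
Product: 17 methyl (3R,4S,5R)-6-bromo-3-(1-hydroxy-5-methyl-2-oxocyclohex-4-en-1-yl)-4-(methoxymethoxy)-2-methylidene-5-{[(2Z)-2-methylbut-2-enoyl]oxy}hept-6-enoate (both configurations at the ring carbinol)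
Conditions: Dess–Martin periodinane (1.1 equiv), NaHCO3, CH2Cl2, 0 °C
Reagents that add atoms: none
Why: Dess–Martin oxidation converts only the secondary ring carbinol (future C1) into the ketone, the tertiary C6 hydroxyl being inert, and buffering prevents dehydration of the skipped enone; the erased carbinol centre removes one source of isomers.

**Step 9**
Reactants: 17 the α-ketol
Product: 19 methyl 2-[(1R,4Z,9S,10S)-10-(methoxymethoxy)-4-methyl-8-methylidene-9-{[(2Z)-2-methylbut-2-enoyl]oxy}-2,7-dioxocyclodec-4-en-1-yl]prop-2-enoate, via chromium alkoxide 18 (not isolated)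
Conditions: [Ir(dF(CF3)ppy)2(dtbbpy)]PF6 (2 mol %), CrCl3 (15 mol %), NiCl2·dme (3 mol %), 2,6-lutidine, DMF, 450 nm LED, 25 °C
Reagents that add atoms: none
Why: Proposed new method: a redox-neutral alkenylative ring expansion in which the excited iridium photocatalyst reduces trivalent to divalent chromium, which with the nickel co-catalyst turns the C10–Br bond into an alkenylchromium that adds 6-exo to the chelating C1 ketone (Nozaki–Hiyama–Kishi step) to give diolate 18, and the oxidised photocatalyst then raises 18 to tetravalent chromium, which cuts the C1–C6 glycol bond and returns divalent chromium, so that the old ring bond is traded for the new C1–C10 bond, the Z olefin of ring A passes unchanged into the ten-membered ring, the mixture at C6 converges and no stereocentre is formed; the closest known reactions are photoredox chromium/nickel alkenylation of carbonyls, chromium-mediated glycol fission and the radical Dowd–Beckwith ring expansion.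

**Step 10**
Reactants: 19 the MOM-protected cyclodecenedione
Product: 21 methyl 2-[(1R,4Z,9S,10S)-10-hydroxy-4-methyl-8-methylidene-9-{[(2Z)-2-methylbut-2-enoyl]oxy}-2,7-dioxocyclodec-4-en-1-yl]prop-2-enoate, via bromomethyl ether 20 (not isolated)
Conditions: Me2BBr, CH2Cl2, −78 °C; then THF, aq. NaHCO3
Reagents that add atoms: none
Why: Lewis-acid cleavage of the MOM acetal at −78 °C (the bromomethyl ether hydrolyses on work-up) frees the C8 hydroxyl without touching the esters, the enone or the skipped olefin; no stereocentre changes.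

**Step 11**
Reactants: 21 the β-hydroxy ketone
Product: 23 (3aR,4S,5S,9Z,11aR)-4-hydroxy-10-methyl-3,6-dimethylidene-2,7-dioxo-2,3,3a,4,5,6,7,8,11,11a-decahydrocyclodeca[b]furan-5-yl (2Z)-2-methylbut-2-enoate, via anti-diol ester 22 (not isolated)
Conditions: Me4NBH(OAc)3, MeCN/AcOH (1:1), −30 °C; then camphorsulfonic acid (cat.), CH2Cl2, 25 °C
Reagents that add atoms: none
Why: Evans–Saksena reduction delivers hydride intramolecularly from the borate on the C8 oxygen, so only the β-hydroxy ketone reacts (the enone is untouched) and C6 is set anti to the C8 hydroxyl (6R); acid then closes the C6 hydroxyl on the ester to the trans-fused γ-lactone, favoured over the cis-fused alternative through the C8 hydroxyl.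

**Step 12**
Reactants: 23 the (Z)-germacradienolide
Product: 24 (3S,4R,6R,7R,8S,9S)-9-[(2Z)-2-methylbut-2-enoyloxy]-3,4-epoxy-8-hydroxy-1-oxogermacra-10(14),11(13)-dien-12,6-olide (CNP0348992.1)
Conditions: mCPBA, NaHCO3, CH2Cl2, 0 °C
Reagents that add atoms: 3-chloroperoxybenzoic acid (OOC(=O)c1cccc(Cl)c1)
Why: Prilezhaev epoxidation attacks only the electron-rich trisubstituted olefin (the enone, methylene lactone and angelate are electron-poor), and the peracid, hydrogen-bonded to the transannular C8 hydroxyl (Henbest-type direction), delivers oxygen to the face carrying that hydroxyl, giving the (3S,4R) cis-epoxide.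

**Compound list**
1 | 3-methylphenol (m-cresol) | Cc1cccc(O)c1 | starting material
2 | 1-methoxy-3-methylbenzene | COc1cccc(C)c1 | intermediate
3 | 1-methoxy-5-methylcyclohexa-1,4-diene | COC1=CCC=C(C)C1 | intermediate
4 | cis-1-methoxy-5-methylcyclohex-4-ene-1,2-diol (racemic; relative configuration shown; not isolated) | CO[C@@]1(O)CC(C)=CC[C@@H]1O | intermediate
5 | 2-hydroxy-5-methylcyclohex-4-en-1-one (racemic) | O=C1CC(C)=CCC1O | intermediate
6 | 3-(methoxymethoxy)prop-1-ene (allyl MOM ether) | C=CCOCOC | starting material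
7 | 2-bromoprop-2-enal (2-bromoacrolein) | C=C(Br)C=O | starting material
8 | [(2Z)-3-(methoxymethoxy)prop-2-en-1-yl]diisopinocampheylborane, both isopinocampheyl groups from (−)-α-pinene (not isolated) | COCO/C=C\CB([C@H]1C[C@H]2C[C@@H]([C@@H]1C)C2(C)C)[C@H]1C[C@H]2C[C@@H]([C@@H]1C)C2(C)C | intermediate
9 | (3R,4S)-2-bromo-4-(methoxymethoxy)hexa-1,5-dien-3-ol | C=C(Br)[C@H](O)[C@@H](OCOC)C=C | intermediate
10 | (2Z)-2-methylbut-2-enoic acid (angelic acid) | C/C=C(/C)C(O)=O | starting material
11 | (2Z)-2-methylbut-2-enoic 2,4,6-trichlorobenzoic anhydride (not isolated) | C/C=C(/C)C(=O)OC(=O)c1c(Cl)cc(Cl)cc1Cl | intermediate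
12 | (3R,4S)-2-bromo-4-(methoxymethoxy)hexa-1,5-dien-3-yl (2Z)-2-methylbut-2-enoate | C=C(Br)[C@H](OC(=O)/C(C)=C\C)[C@@H](OCOC)C=C | intermediate
13 | methyl 2-(bromomethyl)prop-2-enoate | C=C(CBr)C(=O)OC | starting material
14 | methyl (2Z,4S,5R)-6-bromo-2-(bromomethyl)-4-(methoxymethoxy)-5-{[(2Z)-2-methylbut-2-enoyl]oxy}hepta-2,6-dienoate | BrC/C(C(=O)OC)=C\[C@H](OCOC)[C@@H](OC(=O)/C(C)=C\C)C(Br)=C | intermediate
15 | allylindium dibromide derived from 14, Br2In–CH2 in place of BrCH2 (not isolated) | Br[In](Br)C/C(C(=O)OC)=C\[C@H](OCOC)[C@@H](OC(=O)/C(C)=C\C)C(Br)=C | intermediate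
16 | methyl (3R,4S,5R)-6-bromo-3-(1,2-dihydroxy-5-methylcyclohex-4-en-1-yl)-4-(methoxymethoxy)-2-methylidene-5-{[(2Z)-2-methylbut-2-enoyl]oxy}hept-6-enoate (ring hydroxyls cis; both ring configurations) | OC1CC=C(C)CC1(O)[C@H](C(=C)C(=O)OC)[C@H](OCOC)[C@@H](OC(=O)/C(C)=C\C)C(Br)=C | intermediate
17 | methyl (3R,4S,5R)-6-bromo-3-(1-hydroxy-5-methyl-2-oxocyclohex-4-en-1-yl)-4-(methoxymethoxy)-2-methylidene-5-{[(2Z)-2-methylbut-2-enoyl]oxy}hept-6-enoate (both configurations at the ring carbinol) | O=C1CC=C(C)CC1(O)[C@H](C(=C)C(=O)OC)[C@H](OCOC)[C@@H](OC(=O)/C(C)=C\C)C(Br)=C | intermediate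
18 | dichlorochromium 4a-alkoxide of methyl 2-[(1R,2S,3S)-4a,8a-dihydroxy-2-(methoxymethoxy)-7-methyl-4-methylidene-3-{[(2Z)-2-methylbut-2-enoyl]oxy}-1,2,3,4,4a,5,8,8a-octahydronaphthalen-1-yl]prop-2-enoate (not isolated) | Cl[Cr](Cl)OC12CC=C(C)CC1(O)[C@H](C(=C)C(=O)OC)[C@H](OCOC)[C@@H](OC(=O)/C(C)=C\C)C2=C | intermediate
19 | methyl 2-[(1R,4Z,9S,10S)-10-(methoxymethoxy)-4-methyl-8-methylidene-9-{[(2Z)-2-methylbut-2-enoyl]oxy}-2,7-dioxocyclodec-4-en-1-yl]prop-2-enoate | O=C1C/C=C(/C)CC(=O)[C@H](C(=C)C(=O)OC)[C@H](OCOC)[C@@H](OC(=O)/C(C)=C\C)C1=C | intermediate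
20 | methyl 2-[(1R,4Z,9S,10S)-10-(bromomethoxy)-4-methyl-8-methylidene-9-{[(2Z)-2-methylbut-2-enoyl]oxy}-2,7-dioxocyclodec-4-en-1-yl]prop-2-enoate (not isolated) | O=C1C/C=C(/C)CC(=O)[C@H](C(=C)C(=O)OC)[C@H](OCBr)[C@@H](OC(=O)/C(C)=C\C)C1=C | intermediate
21 | methyl 2-[(1R,4Z,9S,10S)-10-hydroxy-4-methyl-8-methylidene-9-{[(2Z)-2-methylbut-2-enoyl]oxy}-2,7-dioxocyclodec-4-en-1-yl]prop-2-enoate | O=C1C/C=C(/C)CC(=O)[C@H](C(=C)C(=O)OC)[C@H](O)[C@@H](OC(=O)/C(C)=C\C)C1=C | intermediate
22 | methyl 2-[(1S,2R,4Z,9S,10S)-2,10-dihydroxy-4-methyl-8-methylidene-9-{[(2Z)-2-methylbut-2-enoyl]oxy}-7-oxocyclodec-4-en-1-yl]prop-2-enoate (not isolated) | O=C1C/C=C(/C)C[C@@H](O)[C@H](C(=C)C(=O)OC)[C@H](O)[C@@H](OC(=O)/C(C)=C\C)C1=C | intermediate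
23 | (3aR,4S,5S,9Z,11aR)-4-hydroxy-10-methyl-3,6-dimethylidene-2,7-dioxo-2,3,3a,4,5,6,7,8,11,11a-decahydrocyclodeca[b]furan-5-yl (2Z)-2-methylbut-2-enoate | C=C1C(=O)O[C@@H]2C/C(C)=C\CC(=O)C(=C)[C@H](OC(=O)/C(C)=C\C)[C@@H](O)[C@@H]12 | intermediate
24 | (3S,4R,6R,7R,8S,9S)-9-[(2Z)-2-methylbut-2-enoyloxy]-3,4-epoxy-8-hydroxy-1-oxogermacra-10(14),11(13)-dien-12,6-olide (CNP0348992.1) | C=C1C(=O)O[C@@H]2C[C@@]3(C)O[C@H]3CC(=O)C(=C)[C@H](OC(=O)/C(C)=C\C)[C@@H](O)[C@@H]12 | target

**Step count and risks**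
Total step count: 12. Longest linear sequence: 9 steps (1→2→3, then 7 to 12; the branch 4→5→6, then 7 to 12, is equally long).

The three steps most likely to fail are 7, 9 and 12.

For step 7, the C7 configuration rests on acyclic 1,2-induction from C8, and chelation of indium by the MOM group could erode or reverse it. The fallback replaces the chelating group by a bulky, non-chelating silyl ether before the coupling. It sets out from 12: Me2BBr at −78 °C gives (3R,4S)-2-bromo-4-hydroxyhexa-1,5-dien-3-yl (2Z)-2-methylbut-2-enoate F1, and TBSOTf with 2,6-lutidine gives the silyl ether F2. Cross-metathesis with 13 gives the silylated allyl bromide F3, and the indium Barbier reaction with 5 gives the silylated diol F4 through an open transition state. Dess–Martin oxidation gives the silylated α-ketol F5 and ring expansion as in step 9 gives the silylated cyclodecenedione F6. HF·pyridine in THF then removes the silyl group and the path comes back to the route at 21.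

For step 9, the proposed photochemical chromium/nickel ring expansion is untested; the allylic angelate next to the alkenyl bromide and the photocatalytic turnover of the chromium diolate are the weak points. The fallback uses known chemistry in two stages and sets out from 17. Stoichiometric CrCl2 with catalytic NiCl2 in DMSO at 25 °C effects the Nozaki–Hiyama–Kishi cyclisation onto the C1 ketone and gives the isolated bicyclic 4a,8a-diol F7. Pb(OAc)4 with pyridine in CH2Cl2 at −20 °C then cleaves the glycol, which completes the ring expansion and comes back at 19.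

For step 12, the face of the ten-membered olefin taken by the peracid is not secured; undirected peripheral attack could give the other cis-epoxide. The fallback places the oxygen on the face opposite to the one an electrophile attacks and sets out from 23. NBS in aqueous acetone at 0 °C gives the (3R,4R)-3-bromo-4-hydroxy bromohydrin F8 (bromonium on the exposed face, water anti at the tertiary C4). Ag2O in CH2Cl2 then closes the epoxide with inversion at C3 and comes back at 24.

**Further compounds**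
F1 | step 7 | (3R,4S)-2-bromo-4-hydroxyhexa-1,5-dien-3-yl (2Z)-2-methylbut-2-enoate | C=C(Br)[C@H](OC(=O)/C(C)=C\C)[C@@H](O)C=C
F2 | step 7 | (3R,4S)-2-bromo-4-[(tert-butyldimethylsilyl)oxy]hexa-1,5-dien-3-yl (2Z)-2-methylbut-2-enoate | C=C(Br)[C@H](OC(=O)/C(C)=C\C)[C@@H](O[Si](C)(C)C(C)(C)C)C=C
F3 | step 7 | methyl (2Z,4S,5R)-6-bromo-2-(bromomethyl)-4-[(tert-butyldimethylsilyl)oxy]-5-{[(2Z)-2-methylbut-2-enoyl]oxy}hepta-2,6-dienoate | BrC/C(C(=O)OC)=C\[C@H](O[Si](C)(C)C(C)(C)C)[C@@H](OC(=O)/C(C)=C\C)C(Br)=C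
F4 | step 7 | methyl (3R,4S,5R)-6-bromo-4-[(tert-butyldimethylsilyl)oxy]-3-(1,2-dihydroxy-5-methylcyclohex-4-en-1-yl)-2-methylidene-5-{[(2Z)-2-methylbut-2-enoyl]oxy}hept-6-enoate (ring hydroxyls cis; both ring configurations) | OC1CC=C(C)CC1(O)[C@H](C(=C)C(=O)OC)[C@H](O[Si](C)(C)C(C)(C)C)[C@@H](OC(=O)/C(C)=C\C)C(Br)=C
F5 | step 7 | methyl (3R,4S,5R)-6-bromo-4-[(tert-butyldimethylsilyl)oxy]-3-(1-hydroxy-5-methyl-2-oxocyclohex-4-en-1-yl)-2-methylidene-5-{[(2Z)-2-methylbut-2-enoyl]oxy}hept-6-enoate (both configurations at the ring carbinol) | O=C1CC=C(C)CC1(O)[C@H](C(=C)C(=O)OC)[C@H](O[Si](C)(C)C(C)(C)C)[C@@H](OC(=O)/C(C)=C\C)C(Br)=C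
F6 | step 7 | methyl 2-[(1R,4Z,9S,10S)-10-[(tert-butyldimethylsilyl)oxy]-4-methyl-8-methylidene-9-{[(2Z)-2-methylbut-2-enoyl]oxy}-2,7-dioxocyclodec-4-en-1-yl]prop-2-enoate | O=C1C/C=C(/C)CC(=O)[C@H](C(=C)C(=O)OC)[C@H](O[Si](C)(C)C(C)(C)C)[C@@H](OC(=O)/C(C)=C\C)C1=C
F7 | step 9 | methyl 2-[(1R,2S,3S)-4a,8a-dihydroxy-2-(methoxymethoxy)-7-methyl-4-methylidene-3-{[(2Z)-2-methylbut-2-enoyl]oxy}-1,2,3,4,4a,5,8,8a-octahydronaphthalen-1-yl]prop-2-enoate (both ring-fusion configurations) | OC12CC=C(C)CC1(O)[C@H](C(=C)C(=O)OC)[C@H](OCOC)[C@@H](OC(=O)/C(C)=C\C)C2=C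
F8 | step 12 | (3R,4R,6R,7R,8S,9S)-3-bromo-4,8-dihydroxy-9-[(2Z)-2-methylbut-2-enoyloxy]-1-oxogermacra-10(14),11(13)-dien-12,6-olide | C=C1C(=O)O[C@@H]2C[C@@](C)(O)[C@H](Br)CC(=O)C(=C)[C@H](OC(=O)/C(C)=C\C)[C@@H](O)[C@@H]12
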